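**Retrosynthetic overview**
1. Target 31 ⇐ lipase deacetylation of 4′-acetate 30. The ten-membered ring (formed last) ⇐ ring-closing metathesis making the C1=C10 Z-alkene of triene 29.
2. C8 ester ⇐ Mitsunobu inversion of carbinol 21 with 4-acetoxytiglic acid 27.
3. α-Methylene-γ-lactone with the C7–C8 bond ⇐ zinc Barbier union of bromomethyl butenolide 17 with 3-methylbut-3-enal 19.
4. Butenolide (second ring) ⇐ Felkin propiolate addition to epoxy aldehyde 8 (C6–C7), hydrostannation/lactonisation, Stille hydroxymethylation.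
5. Epoxide (first ring, C4 and C5) ⇐ catalytic Sharpless epoxidation of nerol 1. Ring order: epoxide → lactone → carbocycle.

Assumption: atom labels C1–C15 are germacrane numbering, and the SMILES is read as written: 1(10)Z alkene, cis-4,5-epoxide (4R,5S), trans-fused 6,12-lactone (6S,7R), 8R ester.

**Step 1**
Reactants: 1 nerol
Product: 2 [(2S,3R)-3-methyl-3-(4-methylpent-3-en-1-yl)oxiran-2-yl]methanol
Conditions: Ti(OiPr)4 (5 mol %), L-(+)-DET (7.5 mol %), t-BuOOH, 4 Å MS, CH2Cl2, −20 °C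
Reagents that add atoms: tert-butyl hydroperoxide CC(C)(C)OO
Why: Catalytic Sharpless asymmetric epoxidation delivers oxygen to one face of the Z-allylic alcohol only, setting C4 (R) and C5 (S) together as the cis-epoxide and leaving the remote alkene untouched.

**Step 2**
Reactants: 2 [(2S,3R)-3-methyl-3-(4-methylpent-3-en-1-yl)oxiran-2-yl]methanol
Product: 3 tert-butyl(dimethyl){[(2S,3R)-3-methyl-3-(4-methylpent-3-en-1-yl)oxiran-2-yl]methoxy}silane
Conditions: TBSCl, imidazole, CH2Cl2, 0 °C → rt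
Reagents that add atoms: tert-butyldimethylsilyl chloride CC(C)(C)[Si](C)(C)Cl
Why: Silyl ether protection of the primary alcohol keeps an epoxy alkoxide (Payne rearrangement) out of the ozonolysis and Wittig steps.

**Step 3**
Reactants: 3 tert-butyl(dimethyl){[(2S,3R)-3-methyl-3-(4-methylpent-3-en-1-yl)oxiran-2-yl]methoxy}silane
Product: 5 3-[(2R,3S)-3-{[tert-butyl(dimethyl)silyl]oxymethyl}-2-methyloxiran-2-yl]propanal, via secondary ozonide 4 (not isolated)
Conditions: O3, CH2Cl2, −78 °C; then PPh3, −78 °C → rt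
Reagents that add atoms: ozone [O-][O+]=O
Why: Ozonolysis with reductive work-up cleaves the only alkene to the aldehyde, and epoxide and silyl ether are inert to ozone.

**Step 4**
Reactants: 5 3-[(2R,3S)-3-{[tert-butyl(dimethyl)silyl]oxymethyl}-2-methyloxiran-2-yl]propanal
Product: 6 {[(2S,3R)-3-(but-3-en-1-yl)-3-methyloxiran-2-yl]methoxy}(tert-butyl)dimethylsilane
Conditions: Ph3PCH3Br, KN(SiMe3)2, THF, 0 °C; then 5, −78 → 0 °C
Reagents that add atoms: methyltriphenylphosphonium bromide C[P+](c1ccccc1)(c1ccccc1)c1ccccc1.[Br-]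
Why: Wittig methylenation with the non-stabilised ylide turns the aldehyde into the terminal vinyl group needed for the metathesis without touching the epoxide.

**Step 5**
Reactants: 6 {[(2S,3R)-3-(but-3-en-1-yl)-3-methyloxiran-2-yl]methoxy}(tert-butyl)dimethylsilane
Product: 7 [(2S,3R)-3-(but-3-en-1-yl)-3-methyloxiran-2-yl]methanol
Conditions: Bu4NF, THF, 0 °C
Reagents that add atoms: none
Why: Fluoride-mediated desilylation frees the primary alcohol under conditions that leave the trisubstituted epoxide alone.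

**Step 6**
Reactants: 7 [(2S,3R)-3-(but-3-en-1-yl)-3-methyloxiran-2-yl]methanol
Product: 8 (2R,3R)-3-(but-3-en-1-yl)-3-methyloxirane-2-carbaldehyde
Conditions: TEMPO (10 mol %), PhI(OAc)2, CH2Cl2, rt
Reagents that add atoms: none
Why: TEMPO/hypervalent-iodine oxidation stops cleanly at the epoxy aldehyde without acid- or base-induced epoxide opening or epimerisation at C5.

**Step 7**
Reactants: 8 (2R,3R)-3-(but-3-en-1-yl)-3-methyloxirane-2-carbaldehyde; 9 methyl propiolate
Product: 10 methyl (4S)-4-[(2S,3R)-3-(but-3-en-1-yl)-3-methyloxiran-2-yl]-4-hydroxybut-2-ynoate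
Conditions: 9, LiN(SiMe3)2, THF, −78 °C; then 8, −78 °C; aq. NH4Cl quench at −78 °C
Reagents that add atoms: none
Why: Non-chelated acetylide 1,2-addition follows the polar Felkin–Anh model (nucleophile anti to the epoxide C–O bond), giving the anti (erythro) epoxy carbinol with C6 S as the major epimer, the minor one being removed by chromatography.

**Step 8**
Reactants: 10 methyl (4S)-4-[(2S,3R)-3-(but-3-en-1-yl)-3-methyloxiran-2-yl]-4-hydroxybut-2-ynoate
Product: 12 (5S)-5-[(2S,3R)-3-(but-3-en-1-yl)-3-methyloxiran-2-yl]-3-(tributylstannyl)furan-2(5H)-one, via stannyl hydroxy enoate 11 (not isolated)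
Conditions: Bu3SnH (slow addition), Pd(PPh3)4 (3 mol %), THF, 0 °C → rt; then 40 °C
Reagents that add atoms: tributyltin hydride CCCC[SnH](CCCC)CCCC
Why: Palladium-catalysed syn-hydrostannation of the ynoate puts tin α to the ester and hydrogen on C7, so the C6 hydroxyl lies cis to the ester and lactonises to the butenolide with C6 unchanged.

**Step 9**
Reactants: 12 (5S)-5-[(2S,3R)-3-(but-3-en-1-yl)-3-methyloxiran-2-yl]-3-(tributylstannyl)furan-2(5H)-one
Product: 13 (5S)-5-[(2S,3R)-3-(but-3-en-1-yl)-3-methyloxiran-2-yl]-3-iodofuran-2(5H)-one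
Conditions: I2, CH2Cl2, 0 °C
Reagents that add atoms: iodine II
Why: Ipso iododestannylation of the vinylstannane is much faster than any reaction of iodine with the terminal alkene or the epoxide.

**Step 10**
Reactants: 13 (5S)-5-[(2S,3R)-3-(but-3-en-1-yl)-3-methyloxiran-2-yl]-3-iodofuran-2(5H)-one; 14 (tributylstannyl)methanol
Product: 15 (5S)-5-[(2S,3R)-3-(but-3-en-1-yl)-3-methyloxiran-2-yl]-3-(hydroxymethyl)furan-2(5H)-one
Conditions: 14, Pd(PPh3)4 (10 mol %), 1,4-dioxane, 85 °C
Reagents that add atoms: none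
Why: Stille cross-coupling: zerovalent palladium inserts into the vinyl C–I bond and the hydroxymethyl group transfers from tin in preference to butyl, installing C13 under neutral conditions that do not epimerise C6.

**Step 11**
Reactants: 15 (5S)-5-[(2S,3R)-3-(but-3-en-1-yl)-3-methyloxiran-2-yl]-3-(hydroxymethyl)furan-2(5H)-one
Product: 17 (5S)-3-(bromomethyl)-5-[(2S,3R)-3-(but-3-en-1-yl)-3-methyloxiran-2-yl]furan-2(5H)-one, via alkoxyphosphonium bromide 16 (not isolated)
Conditions: CBr4, PPh3, CH2Cl2, −20 → 0 °C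
Reagents that add atoms: carbon tetrabromide BrC(Br)(Br)Br
Why: Appel bromination converts the primary allylic alcohol to the bromide at low temperature, conditions under which trisubstituted epoxides are routinely carried.

**Step 12**
Reactants: 18 3-methylbut-3-en-1-ol
Product: 19 3-methylbut-3-enal
Conditions: Dess–Martin periodinane, CH2Cl2, 0 °C → rt; filtered solution used at once
Reagents that add atoms: none
Why: Dess–Martin oxidation is base-free, so the β,γ-unsaturated aldehyde is obtained without isomerisation to the conjugated enal.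

**Step 13**
Reactants: 17 (5S)-3-(bromomethyl)-5-[(2S,3R)-3-(but-3-en-1-yl)-3-methyloxiran-2-yl]furan-2(5H)-one; 19 3-methylbut-3-enal
Product: 21 (4R,5S)-5-[(2S,3R)-3-(but-3-en-1-yl)-3-methyloxiran-2-yl]-4-[(1S)-1-hydroxy-3-methylbut-3-en-1-yl]-3-methylideneoxolan-2-one, via allylzinc bromide 20 (not isolated)
Conditions: Zn dust, THF/sat. aq. NH4Cl, 0 °C → rt
Reagents that add atoms: none
Why: Zinc Barbier allylation (SE2′) bonds C7 to the aldehyde on the ring face opposite the C6 substituent (trans-lactone, 7R) through a chair Zimmerman–Traxler transition state with the aldehyde chain equatorial, which gives the 8S carbinol that step 17 inverts.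

**Step 14**
Reactants: 22 glycolaldehyde (charged as its commercial dimer); 23 ethyl 2-(triphenylphosphoranylidene)propanoate
Product: 24 ethyl (2E)-4-hydroxy-2-methylbut-2-enoate
Conditions: CH2Cl2, 40 °C
Reagents that add atoms: none
Why: Wittig olefination with the stabilised α-methyl ylide gives the E-trisubstituted enoate with high selectivity.

**Step 15**
Reactants: 24 ethyl (2E)-4-hydroxy-2-methylbut-2-enoate
Product: 25 (2E)-4-hydroxy-2-methylbut-2-enoic acid
Conditions: LiOH·H2O, THF/H2O, 0 °C → rt; then 1 M HCl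
Reagents that add atoms: lithium hydroxide [Li+].[OH-]
Why: Saponification of the ethyl ester proceeds without affecting the alkene geometry.

**Step 16**
Reactants: 25 (2E)-4-hydroxy-2-methylbut-2-enoic acid
Product: 27 (2E)-4-acetoxy-2-methylbut-2-enoic acid, via mixed anhydride 26 (not isolated)
Conditions: Ac2O, pyridine, DMAP (cat.), CH2Cl2, 0 °C → rt; then H2O/THF
Reagents that add atoms: acetic anhydride CC(=O)OC(C)=O
Why: O-Acetylation protects the primary alcohol, and the mixed anhydride formed at the acid is hydrolysed at its acetyl carbonyl on aqueous work-up.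

**Step 17**
Reactants: 21 (4R,5S)-5-[(2S,3R)-3-(but-3-en-1-yl)-3-methyloxiran-2-yl]-4-[(1S)-1-hydroxy-3-methylbut-3-en-1-yl]-3-methylideneoxolan-2-one; 27 (2E)-4-acetoxy-2-methylbut-2-enoic acid
Product: 29 (1R)-1-{(2S,3R)-2-[(2S,3R)-3-(but-3-en-1-yl)-3-methyloxiran-2-yl]-4-methylidene-5-oxooxolan-3-yl}-3-methylbut-3-en-1-yl (2E)-4-acetoxy-2-methylbut-2-enoate, via alkoxyphosphonium carboxylate 28 (not isolated)
Conditions: PPh3, DIAD, THF, 0 °C → rt (betaine preformed)
Reagents that add atoms: none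
Why: Mitsunobu esterification displaces the alkoxyphosphonium by the carboxylate in an SN2 step, inverting C8 from S to R while installing the side chain.

**Step 18**
Reactants: 29 (1R)-1-{(2S,3R)-2-[(2S,3R)-3-(but-3-en-1-yl)-3-methyloxiran-2-yl]-4-methylidene-5-oxooxolan-3-yl}-3-methylbut-3-en-1-yl (2E)-4-acetoxy-2-methylbut-2-enoate
Product: 30 (4R,5S,6S,7R,8R,1(10)Z)-8-[(2E)-4-acetoxy-2-methylbut-2-enoyloxy]-4,5-epoxygermacra-1(10),11(13)-dien-12,6-olide
Conditions: second-generation Hoveyda–Grubbs catalyst RuCl2(H2IMes)(=CH-C6H4-2-OiPr) (10–15 mol %), toluene (1 mM), 80 °C, Ar sparge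
Reagents that add atoms: none
Why: Ring-closing metathesis between the vinyl and 2-methylallyl termini closes the ten-membered ring, where the trisubstituted C1=C10 alkene takes the far less strained Z (ring-cis) geometry and the electron-poor exocyclic methylene and tiglate alkenes are much slower partners.

**Step 19**
Reactants: 30 (4R,5S,6S,7R,8R,1(10)Z)-8-[(2E)-4-acetoxy-2-methylbut-2-enoyloxy]-4,5-epoxygermacra-1(10),11(13)-dien-12,6-olide
Product: 31 (4R,5S,6S,7R,8R,1(10)Z)-4,5-epoxy-8-[(2E)-4-hydroxy-2-methylbut-2-enoyloxy]germacra-1(10),11(13)-dien-12,6-olide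
Conditions: immobilised Candida antarctica lipase B (a lipase), n-BuOH, MTBE, 30 °C
Reagents that add atoms: none
Why: Lipase-catalysed transesterification (serine-hydrolase acyl transfer to butanol) removes only the unhindered primary acetate at neutral pH, leaving the hindered conjugated C8 ester, the α-methylene lactone and the epoxide intact.

**Compound list**
1 | nerol, (2Z)-3,7-dimethylocta-2,6-dien-1-ol | CC(C)=CCC/C(C)=C\CO | starting material
2 | [(2S,3R)-3-methyl-3-(4-methylpent-3-en-1-yl)oxiran-2-yl]methanol | CC(C)=CCC[C@@]1(C)O[C@H]1CO | intermediate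
3 | tert-butyl(dimethyl){[(2S,3R)-3-methyl-3-(4-methylpent-3-en-1-yl)oxiran-2-yl]methoxy}silane | CC(C)=CCC[C@@]1(C)O[C@H]1CO[Si](C)(C)C(C)(C)C | intermediate
4 | secondary ozonide, 3-{2-[(2R,3S)-3-{[tert-butyl(dimethyl)silyl]oxymethyl}-2-methyloxiran-2-yl]ethyl}-5,5-dimethyl-1,2,4-trioxolane (epimers at the trioxolane carbon) | CC1(C)OOC(CC[C@@]2(C)O[C@H]2CO[Si](C)(C)C(C)(C)C)O1 | intermediate (not isolated)
5 | 3-[(2R,3S)-3-{[tert-butyl(dimethyl)silyl]oxymethyl}-2-methyloxiran-2-yl]propanal | O=CCC[C@@]1(C)O[C@H]1CO[Si](C)(C)C(C)(C)C | intermediate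
6 | {[(2S,3R)-3-(but-3-en-1-yl)-3-methyloxiran-2-yl]methoxy}(tert-butyl)dimethylsilane | C=CCC[C@@]1(C)O[C@H]1CO[Si](C)(C)C(C)(C)C | intermediate
7 | [(2S,3R)-3-(but-3-en-1-yl)-3-methyloxiran-2-yl]methanol | C=CCC[C@@]1(C)O[C@H]1CO | intermediate
8 | (2R,3R)-3-(but-3-en-1-yl)-3-methyloxirane-2-carbaldehyde | C=CCC[C@@]1(C)O[C@H]1C=O | intermediate
9 | methyl propiolate | C#CC(=O)OC | starting material
10 | methyl (4S)-4-[(2S,3R)-3-(but-3-en-1-yl)-3-methyloxiran-2-yl]-4-hydroxybut-2-ynoate | C=CCC[C@@]1(C)O[C@H]1[C@@H](O)C#CC(=O)OC | intermediate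
11 | methyl (2E,4S)-4-[(2S,3R)-3-(but-3-en-1-yl)-3-methyloxiran-2-yl]-4-hydroxy-2-(tributylstannyl)but-2-enoate | C=CCC[C@@]1(C)O[C@H]1[C@@H](O)/C=C(C(=O)OC)/[Sn](CCCC)(CCCC)CCCC | intermediate (not isolated)
12 | (5S)-5-[(2S,3R)-3-(but-3-en-1-yl)-3-methyloxiran-2-yl]-3-(tributylstannyl)furan-2(5H)-one | C=CCC[C@@]1(C)O[C@H]1[C@H]2OC(=O)C([Sn](CCCC)(CCCC)CCCC)=C2 | intermediate
13 | (5S)-5-[(2S,3R)-3-(but-3-en-1-yl)-3-methyloxiran-2-yl]-3-iodofuran-2(5H)-one | C=CCC[C@@]1(C)O[C@H]1[C@H]2OC(=O)C(I)=C2 | intermediate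
14 | (tributylstannyl)methanol | CCCC[Sn](CCCC)(CCCC)CO | starting material
15 | (5S)-5-[(2S,3R)-3-(but-3-en-1-yl)-3-methyloxiran-2-yl]-3-(hydroxymethyl)furan-2(5H)-one | C=CCC[C@@]1(C)O[C@H]1[C@H]2OC(=O)C(CO)=C2 | intermediate
16 | alkoxyphosphonium bromide of 15, {[(5S)-5-[(2S,3R)-3-(but-3-en-1-yl)-3-methyloxiran-2-yl]-2-oxo-2,5-dihydrofuran-3-yl]methoxy}triphenylphosphonium bromide | C=CCC[C@@]1(C)O[C@H]1[C@H]2OC(=O)C(CO[P+](c3ccccc3)(c3ccccc3)c3ccccc3)=C2.[Br-] | intermediate (not isolated)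
17 | (5S)-3-(bromomethyl)-5-[(2S,3R)-3-(but-3-en-1-yl)-3-methyloxiran-2-yl]furan-2(5H)-one | C=CCC[C@@]1(C)O[C@H]1[C@H]2OC(=O)C(CBr)=C2 | intermediate
18 | 3-methylbut-3-en-1-ol | C=C(C)CCO | starting material
19 | 3-methylbut-3-enal | C=C(C)CC=O | intermediate
20 | allylzinc bromide from 17, bromo{[(5S)-5-[(2S,3R)-3-(but-3-en-1-yl)-3-methyloxiran-2-yl]-2-oxo-2,5-dihydrofuran-3-yl]methyl}zinc | C=CCC[C@@]1(C)O[C@H]1[C@H]2OC(=O)C(C[Zn]Br)=C2 | intermediate (not isolated)
21 | (4R,5S)-5-[(2S,3R)-3-(but-3-en-1-yl)-3-methyloxiran-2-yl]-4-[(1S)-1-hydroxy-3-methylbut-3-en-1-yl]-3-methylideneoxolan-2-one | C=C1C(=O)O[C@H]([C@@H]2O[C@]2(C)CCC=C)[C@H]1[C@@H](O)CC(C)=C | intermediate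
22 | glycolaldehyde (hydroxyacetaldehyde, supplied as its dimer) | OCC=O | starting material
23 | ethyl 2-(triphenylphosphoranylidene)propanoate | CCOC(=O)C(C)=P(c1ccccc1)(c1ccccc1)c1ccccc1 | starting material
24 | ethyl (2E)-4-hydroxy-2-methylbut-2-enoate | CCOC(=O)/C(C)=C/CO | intermediate
25 | (2E)-4-hydroxy-2-methylbut-2-enoic acid | OC(=O)/C(C)=C/CO | intermediate
26 | acetic (2E)-4-acetoxy-2-methylbut-2-enoic anhydride | CC(=O)OC(=O)/C(C)=C/COC(C)=O | intermediate (not isolated)
27 | (2E)-4-acetoxy-2-methylbut-2-enoic acid | OC(=O)/C(C)=C/COC(C)=O | intermediate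
28 | alkoxyphosphonium carboxylate, the C8-O-triphenylphosphonium salt of 21 (8S) with the carboxylate of 27 | C=C1C(=O)O[C@H]([C@@H]2O[C@]2(C)CCC=C)[C@H]1[C@@H](O[P+](c3ccccc3)(c3ccccc3)c3ccccc3)CC(C)=C.[O-]C(=O)/C(C)=C/COC(C)=O | intermediate (not isolated)
29 | (1R)-1-{(2S,3R)-2-[(2S,3R)-3-(but-3-en-1-yl)-3-methyloxiran-2-yl]-4-methylidene-5-oxooxolan-3-yl}-3-methylbut-3-en-1-yl (2E)-4-acetoxy-2-methylbut-2-enoate | C=C1C(=O)O[C@H]([C@@H]2O[C@]2(C)CCC=C)[C@H]1[C@H](OC(=O)/C(C)=C/COC(C)=O)CC(C)=C | intermediate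
30 | (4R,5S,6S,7R,8R,1(10)Z)-8-[(2E)-4-acetoxy-2-methylbut-2-enoyloxy]-4,5-epoxygermacra-1(10),11(13)-dien-12,6-olide | C=C1C(=O)O[C@H]2[C@H]1[C@H](OC(=O)/C(C)=C/COC(C)=O)C/C(C)=C\CC[C@@]1(C)O[C@@H]21 | intermediate
31 | (4R,5S,6S,7R,8R,1(10)Z)-4,5-epoxy-8-[(2E)-4-hydroxy-2-methylbut-2-enoyloxy]germacra-1(10),11(13)-dien-12,6-olide | C=C1C(=O)O[C@H]2[C@H]1[C@H](OC(=O)/C(C)=C/CO)C/C(C)=C\CC[C@@]1(C)O[C@@H]21 | target

**Step count and risks**
Total step count: 19. Longest linear sequence: 15 steps (steps 1–11, 13, 17, 18, 19).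

Risk 1, step 18 (ring-closing metathesis). A ten-membered ring with a trisubstituted alkene may oligomerise or close sluggishly with the bulky C8 ester in place. The fallback sets out from 21 and comes back at 30. Alcohol 21 is cyclised first under the same high-dilution metathesis conditions to the macrocyclic alcohol (4R,5S,6S,7R,8S,1(10)Z)-4,5-epoxy-8-hydroxygermacra-1(10),11(13)-dien-12,6-olide F1. F1 is then esterified with 27 under Mitsunobu conditions (PPh3, DIAD) with inversion at C8 to give 30. This changes the order of ring closure and acylation, so the ring is closed on a smaller substrate with a different conformational bias.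

Risk 2, step 17 (Mitsunobu inversion). The β-branched homoallylic C8 alcohol may eliminate or react with partial retention. The fallback sets out from 21 and comes back at 29. The alcohol is isolated as its chloromethanesulfonate, (1S)-1-{(2S,3S)-2-[(2S,3R)-3-(but-3-en-1-yl)-3-methyloxiran-2-yl]-4-methylidene-5-oxooxolan-3-yl}-3-methylbut-3-en-1-yl chloromethanesulfonate F2 (ClCH2SO2Cl, pyridine, 0 °C). F2 is then displaced in a separate SN2 step by cesium (2E)-4-acetoxy-2-methylbut-2-enoate F3 (made from 27 and Cs2CO3) with 18-crown-6 in toluene, giving 29 with inversion.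

Risk 3, step 7 (substrate-controlled addition). The Felkin–Anh preference at C6 may be modest. The fallback sets out from 10 (used as its mixture with the C6 epimer) and comes back at 10. The mixture is oxidised with Dess–Martin periodinane to the ynone methyl 4-[(2R,3R)-3-(but-3-en-1-yl)-3-methyloxiran-2-yl]-4-oxobut-2-ynoate F4. F4 is reduced under catalyst control by Noyori asymmetric transfer hydrogenation with Ru(p-cymene)[(R,R)-TsDPEN] in 2-propanol, the enantiomer that the alkynyl-as-π-group model predicts for the 4S carbinol, returning 10 as a single epimer.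

**Further compounds**
F1 | step 18 | (4R,5S,6S,7R,8S,1(10)Z)-4,5-epoxy-8-hydroxygermacra-1(10),11(13)-dien-12,6-olide | C=C1C(=O)O[C@H]2[C@H]1[C@@H](O)C/C(C)=C\CC[C@@]1(C)O[C@@H]21
F2 | step 17 | (1S)-1-{(2S,3S)-2-[(2S,3R)-3-(but-3-en-1-yl)-3-methyloxiran-2-yl]-4-methylidene-5-oxooxolan-3-yl}-3-methylbut-3-en-1-yl chloromethanesulfonate | C=C1C(=O)O[C@H]([C@@H]2O[C@]2(C)CCC=C)[C@H]1[C@@H](OS(=O)(=O)CCl)CC(C)=C
F3 | step 17 | cesium (2E)-4-acetoxy-2-methylbut-2-enoate | [Cs+].[O-]C(=O)/C(C)=C/COC(C)=O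
F4 | step 7 | methyl 4-[(2R,3R)-3-(but-3-en-1-yl)-3-methyloxiran-2-yl]-4-oxobut-2-ynoate | C=CCC[C@@]1(C)O[C@H]1C(=O)C#CC(=O)OC
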